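**Conventions.** Bicyclic compounds carry biogenetic numbering: C1 = benzoyl bridgehead, C2/C4 = ring carbonyls flanking C3, C5 = geranyl bridgehead, C6 = CH2, C7, C8 = CMe2, C9 = bridging carbonyl. "Endo" means pointing towards C3, "exo" away from it. Geranyl = (2E)-3,7-dimethylocta-2,6-dien-1-yl; prenyl = 3-methylbut-2-en-1-yl. The sense of induction by the phosphate in step 5 is to be established on the first run.

## Retrosynthetic overview

1. 20 ⇐ 18: one-pot oxidative enol–olefin–O2 cascade; the C3–C2' bond closes the homoadamantane, O2 capture and peroxyl closure build the 1,2-dioxepane.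
2. 18 ⇐ 15 ⇐ 14: endo C7 prenyl from C7=CH2 (exo-face hydroboration, B-alkyl Suzuki); C7=CH2 from the C7 ketone (Wittig).
3. 14 ⇐ 12 ⇐ 9: C3 prenyl by Tsuji–Trost allylation of the dione freed by retro-Claisen loss of the second benzoyl group.
4. Key: 9 ⇐ 8: C1–C8 bond from a C8 enolonium (tertiary α-bromo ketone, silver) and a triketone enol carbon; a chiral phosphate desymmetrises the two benzoyl arms.
5. 8 ⇐ 5 + 7 (dearomative C-alkylation); 5 ⇐ phloroglucinol, benzoyl chloride, geranyl bromide. Ring order: trione ring (from the arene) → ring B (bicyclo[3.3.1]) → homoadamantane → dioxepane.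

## Route

Step 1
Reactants: 1 phloroglucinol; 2 benzoyl chloride (2.2 equiv)
Product: 3 2,4-dibenzoylphloroglucinol
Conditions: AlCl3 (4.5 equiv), PhNO2, 65 °C; then 1 M HCl
Reagents that add atoms: none
Why: Double Friedel–Crafts C-acylation of the electron-rich triol stops at the diketone because each acyl group deactivates the ring, leaving one free ring carbon.

Step 2
Reactants: 3 2,4-dibenzoylphloroglucinol; 4 geranyl bromide (1.0 equiv)
Product: 5 2,4-dibenzoyl-6-geranylphloroglucinol
Conditions: KOH (10 % aq.), 0 → 23 °C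
Reagents that add atoms: none
Why: Phenolate C-allylation in water goes to the only non-acylated ring carbon; the E-alkene is untouched (SN2).

Step 3
Reactants: 6 3-methylbutan-2-one
Product: 7 1,3-dibromo-3-methylbutan-2-one
Conditions: Br2 (2.0 equiv), HBr (cat.), AcOH, 0 → 23 °C
Reagents that add atoms: bromine, BrBr
Why: Acid-catalysed ketone α-bromination takes the tertiary position first (more substituted enol) and then the methyl group.

Step 4
Reactants: 5 2,4-dibenzoyl-6-geranylphloroglucinol; 7 1,3-dibromo-3-methylbutan-2-one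
Product: 8 6-geranyl-6-(3-bromo-3-methyl-2-oxobutyl) dearomatised dibenzoyl dienol
Conditions: LiN(SiMe3)2 (3.0 equiv), THF, −78 °C; then 7, −78 → −20 °C; NH4Cl (aq.)
Reagents that add atoms: none
Why: Alkylative dearomatisation: the lithium trianion attacks the primary α-bromo ketone carbon by SN2 (the tertiary bromide cannot react this way) at C6, the only ring carbon without an acyl group. The product is achiral because the two benzoyl arms are equivalent; O-alkylation is the competing path.

Step 5
Reactants: 8 dearomatised bromo ketone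
Product: 9 (1R,5S)-1,3-dibenzoyl-5-geranyl-8,8-dimethylbicyclo[3.3.1]nonane tetraone (C3 triketone enolised)
Conditions: Ag2CO3 (0.55 equiv), TRIP [3,3'-bis(2,4,6-triisopropylphenyl)-1,1'-binaphthalene-2,2'-diyl hydrogen phosphate] (10 mol %; the enantiomer that delivers the (1R,5S) product), 4 Å MS, PhMe, −20 → 23 °C, dark
Reagents that add atoms: none
Why: Proposed new method: monovalent silver abstracts the tertiary bromide and unmasks C8 as an α-keto carbenium (oxyallyl-type enolonium, the reversed-polarity form of a ketone α-carbon). The enol carbon of one benzoyl triketone arm, far more nucleophilic than the geranyl alkenes, captures it through a chair six-membered transition state; attack at the other cationic terminus would need a four-membered ring, and neutral enols add to carbocations at carbon. This forges the quaternary–quaternary C1–C8 bond as a 1,4-dicarbonyl, and the chiral phosphate counter-anion selects one of the two enantiotopic arms, setting C1 (R) and C5 (S) together. Closest known types: silver-promoted α-alkylation with tertiary α-bromo ketones and chiral silver phosphate ion-pair catalysis of halide abstraction.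

Step 6
Reactants: 9 bicyclic dibenzoyl tetraone
Product: 12 (1R,5S)-1-benzoyl-5-geranyl-2-hydroxy-8,8-dimethylbicyclo[3.3.1]non-2-ene-4,7,9-trione, via 3-chloro-3-benzoyl tetraketone 10 (not isolated), via 3-chloro enol 11 (not isolated)
Conditions: NaOMe (1.0 equiv), THF/MeOH, −40 °C, NCS (1.05 equiv); NaOMe (1.5 equiv), 0 °C; then Zn, AcOH, 23 °C
Reagents that add atoms: N-chlorosuccinimide, O=C1CCC(=O)N1Cl
Why: Deacylative halogenation: C3 chlorination makes the C3 benzoyl ketone non-enolisable, methoxide cleaves it by retro-Claisen (leaving group = chloro-diketone enolate), and zinc removes chlorine (α-halo ketone dehalogenation). The bridgehead benzoyl survives because its loss would need a bridgehead enolate; C1 and C5 are untouched.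

Step 7
Reactants: 12 debenzoylated dione; 13 prenyl acetate (1.05 equiv)
Product: 14 (1R,5S)-1-benzoyl-5-geranyl-2-hydroxy-8,8-dimethyl-3-prenylbicyclo[3.3.1]non-2-ene-4,7,9-trione
Conditions: Pd(PPh3)4 (5 mol %), Et3N (1.2 equiv), THF, 40 °C
Reagents that add atoms: none
Why: Tsuji–Trost allylation: the soft dione enolate attacks the unsubstituted terminus of the π-prenyl palladium complex (linear product, O-allylation reversible); C3 stays sp2, so no stereocentre is formed.

Step 8
Reactants: 14 C3-prenyl trione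
Product: 15 (1R,5S)-1-benzoyl-5-geranyl-2-hydroxy-8,8-dimethyl-7-methylidene-3-prenylbicyclo[3.3.1]non-2-ene-4,9-dione
Conditions: Ph3PCH3Br (4 equiv), KOtBu (3.8 equiv), THF, 0 → 45 °C
Reagents that add atoms: methyltriphenylphosphonium bromide, C[P+](c1ccccc1)(c1ccccc1)c1ccccc1.[Br-]
Why: Wittig methylenation reacts only at the C7 cyclohexanone; C9 and the aryl ketone sit between quaternary carbons and the β-diketone is protected as its enolate.

Step 9
Reactants: 15 C7-methylidene dione; 16 1-bromo-2-methylprop-1-ene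
Product: 18 (1R,5S,7S)-1-benzoyl-5-geranyl-2-hydroxy-8,8-dimethyl-3,7-diprenylbicyclo[3.3.1]non-2-ene-4,9-dione (7-endo), via B-alkyl-9-BBN borane 17 (not isolated)
Conditions: 9-BBN (2.5 equiv), THF, 0 → 23 °C; then 16, Pd(dppf)Cl2 (5 mol %), K3PO4 (3 M aq.), DMF, 50 °C
Reagents that add atoms: 9-borabicyclo[3.3.1]nonane, [H]B1C2CCCC1CCC2
Why: 9-BBN hydroborates the 1,1-disubstituted alkene in preference to the trisubstituted ones and from the exo face (the endo face is shielded by the C2–C3–C4 bridge), so H ends exo and the CH2B arm endo, setting C7 (S). B-alkyl Suzuki–Miyaura coupling then completes the endo prenyl group.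

Step 10
Reactants: 18 7-endo bicyclic enol
Product: 20 CNP0148771.1, via tertiary hydroperoxide 19 (not isolated)
Conditions: Mn(OAc)3·2H2O (0.2 equiv), O2 (1 atm), AcOH, 23 °C; then PPh3 (1.2 equiv), CH2Cl2, 0 °C
Reagents that add atoms: dioxygen, O=O
Why: Proposed new method: trivalent manganese oxidises the C3 enol to an electrophilic α,α-dicarbonyl radical, which adds to C2' of the endo C7 prenyl group held over it; the bridgehead geranyl and benzoyl groups are equatorial and cannot reach C3. C3 (R) is forced by the cage, and C2' (S) is expected because the CMe2 end turns to the less hindered C4/C6 side. The tertiary radical traps O2, the peroxyl radical closes 7-exo on the C3 prenyl alkene (sets C2''; its sense is not secured), a second O2 gives hydroperoxide 19, and PPh3 reduces only the hydroperoxide. Closest known types: Mn(OAc)3/O2 peroxidation of 1,3-dicarbonyls with alkenes and oxidative radical cyclisations of polyprenylated acylphloroglucinol enols.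

## Compound list

1 | benzene-1,3,5-triol (phloroglucinol) | Oc1cc(O)cc(O)c1 | starting material
2 | benzoyl chloride | O=C(Cl)c1ccccc1 | starting material
3 | (2,4,6-trihydroxy-1,3-phenylene)bis(phenylmethanone) (2,4-dibenzoylphloroglucinol) | O=C(c1ccccc1)c1c(O)cc(O)c(C(=O)c2ccccc2)c1O | intermediate
4 | (2E)-1-bromo-3,7-dimethylocta-2,6-diene (geranyl bromide) | BrC/C=C(\C)CCC=C(C)C | starting material
5 | {5-[(2E)-3,7-dimethylocta-2,6-dien-1-yl]-2,4,6-trihydroxy-1,3-phenylene}bis(phenylmethanone) | O=C(c1ccccc1)c1c(O)c(C/C=C(\C)CCC=C(C)C)c(O)c(C(=O)c2ccccc2)c1O | intermediate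
6 | 3-methylbutan-2-one | CC(C)C(C)=O | starting material
7 | 1,3-dibromo-3-methylbutan-2-one | CC(C)(Br)C(=O)CBr | intermediate
8 | 2,4-dibenzoyl-6-(3-bromo-3-methyl-2-oxobutyl)-6-geranyl-3,5-dihydroxycyclohexa-2,4-dien-1-one (achiral; the two ring halves exchange by enol tautomerism) | O=C1C(C(=O)c2ccccc2)=C(O)C(C(=O)c2ccccc2)=C(O)C1(CC(=O)C(C)(C)Br)C/C=C(\C)CCC=C(C)C | intermediate
9 | (1R,5S)-1,3-dibenzoyl-5-geranyl-2-hydroxy-8,8-dimethylbicyclo[3.3.1]non-2-ene-4,7,9-trione | CC(C)=CCC/C(C)=C/C[C@]12CC(=O)C(C)(C)[C@@](C(=O)c3ccccc3)(C2=O)C(O)=C(C(=O)c3ccccc3)C1=O | intermediate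
10 | 1,3-dibenzoyl-3-exo-chloro-5-geranyl-8,8-dimethylbicyclo[3.3.1]nonane-2,4,7,9-tetrone, bridgeheads as in 9 | CC(C)=CCC/C(C)=C/C[C@]12CC(=O)C(C)(C)[C@@](C(=O)c3ccccc3)(C2=O)C(=O)[C@](Cl)(C(=O)c3ccccc3)C1=O | intermediate (not isolated)
11 | 1-benzoyl-3-chloro-5-geranyl-2-hydroxy-8,8-dimethylbicyclo[3.3.1]non-2-ene-4,7,9-trione, bridgeheads as in 9 | CC(C)=CCC/C(C)=C/C[C@]12CC(=O)C(C)(C)[C@@](C(=O)c3ccccc3)(C2=O)C(O)=C(Cl)C1=O | intermediate (not isolated)
12 | (1R,5S)-1-benzoyl-5-geranyl-2-hydroxy-8,8-dimethylbicyclo[3.3.1]non-2-ene-4,7,9-trione | CC(C)=CCC/C(C)=C/C[C@]12CC(=O)C(C)(C)[C@@](C(=O)c3ccccc3)(C2=O)C(O)=CC1=O | intermediate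
13 | 3-methylbut-2-en-1-yl acetate (prenyl acetate) | CC(=O)OCC=C(C)C | starting material
14 | (1R,5S)-1-benzoyl-5-geranyl-2-hydroxy-8,8-dimethyl-3-prenylbicyclo[3.3.1]non-2-ene-4,7,9-trione | CC(C)=CCC/C(C)=C/C[C@]12CC(=O)C(C)(C)[C@@](C(=O)c3ccccc3)(C2=O)C(O)=C(CC=C(C)C)C1=O | intermediate
15 | (1R,5S)-1-benzoyl-5-geranyl-2-hydroxy-8,8-dimethyl-7-methylidene-3-prenylbicyclo[3.3.1]non-2-ene-4,9-dione | CC(C)=CCC/C(C)=C/C[C@]12CC(=C)C(C)(C)[C@@](C(=O)c3ccccc3)(C2=O)C(O)=C(CC=C(C)C)C1=O | intermediate
16 | 1-bromo-2-methylprop-1-ene | CC(C)=CBr | starting material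
17 | (1R,5S,7S)-1-benzoyl-7-endo-[(9-borabicyclo[3.3.1]nonan-9-yl)methyl]-5-geranyl-2-hydroxy-8,8-dimethyl-3-prenylbicyclo[3.3.1]non-2-ene-4,9-dione (drawn as the free enol) | CC(C)=CCC/C(C)=C/C[C@]12C[C@H](CB3C4CCCC3CCC4)C(C)(C)[C@@](C(=O)c3ccccc3)(C2=O)C(O)=C(CC=C(C)C)C1=O | intermediate (not isolated)
18 | (1R,5S,7S)-1-benzoyl-5-geranyl-2-hydroxy-8,8-dimethyl-3,7-diprenylbicyclo[3.3.1]non-2-ene-4,9-dione (7-endo prenyl) | CC(C)=CCC/C(C)=C/C[C@]12C[C@H](CC=C(C)C)C(C)(C)[C@@](C(=O)c3ccccc3)(C2=O)C(O)=C(CC=C(C)C)C1=O | intermediate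
19 | hydroperoxide of the target (C(CH3)2OOH in place of C(CH3)2OH; all six stereocentres as in 20) | CC(C)=CCC/C(C)=C/C[C@]12C[C@@H]3C[C@@H]4C(C)(C)OO[C@H](C(C)(C)OO)C[C@@]4(C1=O)C(=O)[C@](C(=O)c1ccccc1)(C2=O)C3(C)C | intermediate (not isolated)
20 | CNP0148771.1: homoadamantane trione fused to a 1,2-dioxepane; C1 R, C3 R, C5 S, C7 S, C2' S (cage CH bearing CMe2O), C2'' S (dioxepane CH–O) | CC(C)=CCC/C(C)=C/C[C@]12C[C@@H]3C[C@@H]4C(C)(C)OO[C@H](C(C)(C)O)C[C@@]4(C1=O)C(=O)[C@](C(=O)c1ccccc1)(C2=O)C3(C)C | target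

## Step count and risk

Total steps: 10. Longest linear sequence: 9 (steps 1, 2, 4, 5, 6, 7, 8, 9, 10).

**Step 5 (silver/chiral phosphate enolonium closure).** Risks are O- instead of C-capture and low enantioselectivity. The fallback sets out from 5 and returns at 9. Compound 5 is C-alkylated with commercial 1-bromo-3-methylbutan-2-one (LiN(SiMe3)2, THF) to the isopropyl ketone adduct F1. Thermodynamic silylation (Me3SiOTf, Et3N) gives the tris(trimethylsilyl) enol ether F2. A C2-symmetric chiral diacetoxy(aryl)iodane (trivalent iodine; BF3·OEt2, CH2Cl2, −78 °C) oxidises the electron-rich C8 enol ether of F2 to the same C8 enolonium. The silylated triketone carbon, a carbon-only nucleophile, captures it, so O-alkylation is excluded and the chiral iodane takes over the desymmetrisation; desilylation on work-up gives 9.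

**Step 6 (chlorinative debenzoylation).** Risks are chlorine transfer to alkenes and ring-opening retro-Claisen. The fallback sets out from 9 and returns at 14, bypassing 12. Compound 9 is treated with prenyl acetate 13, Pd(PPh3)4 and NaOMe in THF/MeOH. C-prenylation of the triketone enolate gives the 3-benzoyl-3-prenyl tetraketone F3, whose C3 benzoyl group is now non-enolisable and is cleaved by methoxide (alkylative retro-Claisen) to give 14 directly.

**Step 10 (oxidative peroxide cascade).** Risks are C3 hydroxylation, arrest at an open hydroperoxide, and the wrong C2'' epimer. The fallback sets out from 18 and returns at 19. NBS converts 18 into the 3-bromo-3-prenyl diketone F4, an isolable two-electron enolonium equivalent. AgBF4 with ethereal H2O2 at −40 °C ionises F4; the endo prenyl alkene closes the homoadamantane and the tertiary cation is trapped as the homoadamantyl tertiary hydroperoxide F5. F5 is then cyclised through its peroxyl radical (Cu(OTf)2 cat., O2, MeCN) onto the C3 prenyl group to give 19, which is reduced with PPh3 as in step 10. Separating C–C formation from dioxepane closure allows each to be optimised and the C2'' epimers to be separated at 19.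

## Further compounds

F1 | step 5 | 2,4-dibenzoyl-6-geranyl-3,5-dihydroxy-6-(3-methyl-2-oxobutyl)cyclohexa-2,4-dien-1-one | O=C1C(C(=O)c2ccccc2)=C(O)C(C(=O)c2ccccc2)=C(O)C1(CC(=O)C(C)C)C/C=C(\C)CCC=C(C)C
F2 | step 5 | 2,4-dibenzoyl-6-geranyl-6-[3-methyl-2-(trimethylsilyloxy)but-2-en-1-yl]-3,5-bis(trimethylsilyloxy)cyclohexa-2,4-dien-1-one | O=C1C(C(=O)c2ccccc2)=C(O[Si](C)(C)C)C(C(=O)c2ccccc2)=C(O[Si](C)(C)C)C1(CC(O[Si](C)(C)C)=C(C)C)C/C=C(\C)CCC=C(C)C
F3 | step 6 | 1,3-dibenzoyl-5-geranyl-8,8-dimethyl-3-exo-prenylbicyclo[3.3.1]nonane-2,4,7,9-tetrone, bridgeheads as in 9 | CC(C)=CCC/C(C)=C/C[C@]12CC(=O)C(C)(C)[C@@](C(=O)c3ccccc3)(C2=O)C(=O)[C@](CC=C(C)C)(C(=O)c3ccccc3)C1=O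
F4 | step 10 | 1-benzoyl-3-exo-bromo-5-geranyl-8,8-dimethyl-3,7-diprenylbicyclo[3.3.1]nonane-2,4,9-trione, C1, C5, C7 as in 18 | CC(C)=CCC/C(C)=C/C[C@]12C[C@H](CC=C(C)C)C(C)(C)[C@@](C(=O)c3ccccc3)(C2=O)C(=O)[C@](Br)(CC=C(C)C)C1=O
F5 | step 10 | homoadamantane trione with C(CH3)2OOH on the cage CH and an intact C3 prenyl group, cage stereocentres as in 20 | CC(C)=CCC/C(C)=C/C[C@]12C[C@@H]3C[C@H](C(C)(C)OO)[C@](CC=C(C)C)(C1=O)C(=O)[C@](C(=O)c1ccccc1)(C2=O)C3(C)C
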